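**Plan**

- Numbering used for atoms: ring C5–C10 with C5 (bears C4(=C3H2)C15H2OH), C6 (OH), C7 (bears C11(=C13H2)C12O2H), C8 (acyloxy), C9 (CH2), C10 (quaternary, C14 methyl, C1=C2 vinyl).
- Retrosynthesis cuts, in order: the C15–O bond (late allylic oxidation) and the C12 acid oxidation level; the O–CO bond of the C8 ester; the C9–C10 ring bond, which opens the cyclohexane; then C9=C8 (lactone methylenation), O–C8 (eight-membered lactone), C5–C10 (Heck) and C6–C7 (aldol).
- Enabling feature: with C8 as a ketone, O=C8–C9–C10–C1=C2 is a γ,δ-unsaturated carbonyl (Claisen) unit. Because C8 and C10 are also joined through C7–C6–C5, the allyl vinyl ether C9=C8–O–C2–C1=C10 is an eight-membered cyclic enol ether, a temporary ring whose O–C2 bond is absent from the target and breaks as C9–C10 forms.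
- Forward order: Evans aldol (C6–C7); O6-tethered 6-exo Heck (C5–C10, ring-locked (Z)-C10=C1); imide cleavage, lactone reduction and macrolactonization to the oxocinone; Tebbe methylenation; Claisen ring contraction (the only carbocycle arises here); C8 reduction, esterification, C12 and C15 oxidations, desilylation.
- Stereochemistry: C6 and C7 from the (S)-4-benzyl-oxazolidinone auxiliary; C5 from C6 by allylic 1,3-strain in the tethered Heck; C10 from C5–C7 through the bridged chair-like Claisen transition state; C8 by thermodynamically controlled SmI2 reduction; the side-chain (Z)-alkene from an Ando-type olefination.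

Key step: step 13

Remark: 2-oxoethyl acetate, diphenyl phosphite and tert-butyl 2-bromopropanoate are taken as commercial; atom labels in the Why lines follow the numbering above.

**Route**

Step 1
Reactants: 1 4-methoxybenzyl alcohol; 2 3-chloro-2-(chloromethyl)prop-1-ene
Product: 3 1-({[2-(chloromethyl)prop-2-en-1-yl]oxy}methyl)-4-methoxybenzene
Conditions: NaH, THF/DMF, 0 °C → rt, threefold excess of 2
Reagents that add atoms: none
Why: Williamson ether synthesis of the alkoxide of 1 with one of the two equivalent allylic chlorides of 2, the excess of 2 suppressing the bis-ether.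

Step 2
Reactants: 3 allylic chloride
Product: 5 3-({[(4-methoxyphenyl)methyl]oxy}methyl)but-3-enoic acid, via allylmagnesium chloride 4 (not isolated)
Conditions: Mg, THF, 0 °C; CO2, −20 °C; aq. HCl
Reagents that add atoms: carbon dioxide O=C=O
Why: Carboxylation of an allylic Grignard reagent whose two allyl termini are equivalent, so that only the β,γ-unsaturated acid can form.

Step 3
Reactants: 5 butenoic acid; 6 (4S)-4-benzyl-1,3-oxazolidin-2-one
Product: 8 (4S)-4-benzyl-3-[3-({[(4-methoxyphenyl)methyl]oxy}methyl)but-3-enoyl]-1,3-oxazolidin-2-one, via pivalic mixed anhydride 7 (not isolated)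
Conditions: t-BuCOCl, Et3N, THF, −20 °C; then 6, LiCl, rt
Reagents that add atoms: none
Why: N-acylation of the oxazolidinone through the mixed pivalic anhydride, which is attacked at its less hindered carbonyl group.

Step 4
Reactants: 8 acyl oxazolidinone; 9 3-methylbut-2-enal
Product: 11 (4S)-4-benzyl-3-[(2S,3R)-3-hydroxy-2-(3-{[(4-methoxyphenyl)methyl]oxy}prop-1-en-2-yl)-5-methylhex-4-enoyl]-1,3-oxazolidin-2-one, via boron enolate 10 (not isolated)
Conditions: Bu2BOTf, i-Pr2NEt, CH2Cl2, 0 °C; 9, −78 → 0 °C; pH 7 buffer, MeOH, H2O2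
Reagents that add atoms: none
Why: Evans syn-aldol reaction in which the (Z)-boron dienolate reacts at its α-carbon through a Zimmerman–Traxler chair on the face away from the benzyl group, which sets C7 (S) and C6 (R) together.

Step 5
Reactants: 12 but-2-ynoic acid
Product: 13 (2Z)-3-iodobut-2-enoic acid
Conditions: NaI, AcOH, 115 °C
Reagents that add atoms: sodium iodide [Na+].[I-]
Why: Hydroiodination of the ynoic acid by conjugate addition of iodide and protonation, which should place iodine cis to the carboxyl group.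

Step 6
Reactants: 11 aldol adduct; 13 iodo acid
Product: 14 (4S)-4-benzyl-3-[(2S,3R)-3-{[(2Z)-3-iodobut-2-enoyl]oxy}-2-(3-{[(4-methoxyphenyl)methyl]oxy}prop-1-en-2-yl)-5-methylhex-4-enoyl]-1,3-oxazolidin-2-one
Conditions: N,N′-diisopropylcarbodiimide, DMAP (cat.), CH2Cl2, 0 °C
Reagents that add atoms: none
Why: Steglich esterification of the secondary allylic alcohol under near-neutral conditions that should leave the β-acyloxy imide and the (Z)-iodoalkene intact.

Step 7
Reactants: 14 iodoenoate ester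
Product: 15 (4S)-4-benzyl-3-{(2S)-3-({[(4-methoxyphenyl)methyl]oxy}methyl)-2-[(2R,3R)-4-methyl-6-oxo-3-(prop-1-en-2-yl)-3,6-dihydro-2H-pyran-2-yl]but-3-enoyl}-1,3-oxazolidin-2-one
Conditions: Pd(OAc)2 (cat.), PPh3, Ag2CO3, MeCN, 70 °C
Reagents that add atoms: none
Why: Intramolecular Heck reaction in the 6-exo-trig mode, in which syn-carbopalladation occurs on the alkene face carrying the tethering oxygen while allylic 1,3-strain holds H-6 eclipsed with the cis-methyl group, which sets C5 trans to the C6 side chain, and β-hydride elimination from a methyl group leaves the isopropenyl group.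

Step 8
Reactants: 15 imide lactone
Product: 17 (2S)-3-({[(4-methoxyphenyl)methyl]oxy}methyl)-2-[(2R,3R)-4-methyl-6-oxo-3-(prop-1-en-2-yl)-3,6-dihydro-2H-pyran-2-yl]but-3-enoic acid, via peroxy acid 16 (not isolated)
Conditions: LiOH, H2O2, THF/H2O, 0 °C; Na2SO3; HCl to pH 3
Reagents that add atoms: hydrogen peroxide OO
Why: Hydroperoxide cleavage of the N-acyl oxazolidinone at the exocyclic carbonyl group, the acidic work-up re-closing any opened δ-lactone.

Step 9
Reactants: 17 acid lactone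
Product: 18 (2S,3R,4R,5Z)-3,7-dihydroxy-2-(3-{[(4-methoxyphenyl)methyl]oxy}prop-1-en-2-yl)-5-methyl-4-(prop-1-en-2-yl)hept-5-enoic acid
Conditions: LiBH4, THF/MeOH, 0 °C → rt
Reagents that add atoms: none
Why: Chemoselective borohydride reduction of the unsaturated δ-lactone to the (Z)-allylic diol, the lithium carboxylate being inert and the alkene geometry fixed by the former ring.

Step 10
Reactants: 18 dihydroxy acid
Product: 20 (3S,4R,5R,6Z)-4-hydroxy-3-(3-{[(4-methoxyphenyl)methyl]oxy}prop-1-en-2-yl)-6-methyl-5-(prop-1-en-2-yl)-3,4,5,8-tetrahydro-2H-oxocin-2-one, via mixed anhydride 19 (not isolated)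
Conditions: 2-methyl-6-nitrobenzoic anhydride, DMAP, CH2Cl2, rt, slow addition of 18 (2 mM)
Reagents that add atoms: none
Why: Shiina macrolactonization in which the primary allylic hydroxyl attacks the mixed anhydride, the (Z)-alkene and three ring substituents favouring the eight-membered ring over β-lactone or oligomer formation.

Step 11
Reactants: 20 hydroxy lactone
Product: 21 (3S,4R,5R,6Z)-3-(3-{[(4-methoxyphenyl)methyl]oxy}prop-1-en-2-yl)-6-methyl-5-(prop-1-en-2-yl)-4-[(triethylsilyl)oxy]-3,4,5,8-tetrahydro-2H-oxocin-2-one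
Conditions: Et3SiOSO2CF3, 2,6-lutidine, CH2Cl2, −78 °C
Reagents that add atoms: triethylsilyl trifluoromethanesulfonate CC[Si](CC)(CC)OS(=O)(=O)C(F)(F)F
Why: Silyl ether formation at the hindered secondary hydroxyl with a silyl triflate and a non-nucleophilic base.

Step 12
Reactants: 21 silylated lactone
Product: 22 (3S,4R,5R,6Z)-3-(3-{[(4-methoxyphenyl)methyl]oxy}prop-1-en-2-yl)-6-methyl-2-methylidene-5-(prop-1-en-2-yl)-4-[(triethylsilyl)oxy]-3,4,5,8-tetrahydro-2H-oxocine
Conditions: Cp2Ti(μ-Cl)(μ-CH2)AlMe2, pyridine, THF/toluene, −40 → 0 °C; aq. NaOH; filtration through basic Al2O3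
Reagents that add atoms: Cp2Ti(μ-Cl)(μ-CH2)AlMe2 (Tebbe reagent) C[Al-]1(C)C[Ti](C2C=CC=C2)(C2C=CC=C2)[Cl+]1
Why: Tebbe methylenation of the lactone carbonyl group at low temperature, which should give the acid-sensitive exocyclic enol ether without enolizing C7.

Step 13
Reactants: 22 cyclic enol ether
Product: 23 (2S,3R,4R,5R)-5-ethenyl-2-(3-{[(4-methoxyphenyl)methyl]oxy}prop-1-en-2-yl)-5-methyl-4-(prop-1-en-2-yl)-3-[(triethylsilyl)oxy]cyclohexan-1-one
Conditions: toluene, Et3N (trace), 130 °C, sealed tube, base-washed glass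
Reagents that add atoms: none
Why: Thermal Claisen ([3,3]-sigmatropic) rearrangement of the allyl vinyl ether C9=C8–O–C2–C1=C10, in which the C9–C10 bond forms as the O–C2 bond breaks and the C8 ketone, the C1=C2 vinyl group and the quaternary C10 appear in one concerted event. The closest known reaction types are the Tebbe methylenation–Claisen sequence of unsaturated lactones and the ring-contracting Claisen rearrangement of medium-ring lactone ketene acetals. The cyclohexane closes transannularly, C9 bridging C8 and C10 across the oxocine through a bicyclo[3.3.1]-like chair–chair transition state, so the eight-membered ether contracts to the six-membered carbocycle. C10 is the only new stereocenter and is controlled by C6: the O–C2–C1 bridge can lie only on the ring face where C6 carries hydrogen, with the silyloxy group and the C7 side chain equatorial and the C5 isopropenyl group axial on the other face, so the vinyl group should end cis to H-6 and trans to the isopropenyl group (10R). The step needs this face selectivity and the concerted path over ionization or hydrolysis of the enol ether; the ring-locked (Z)-alkene allows only the bridged geometry, and base-washed glass with a trace of Et3N keeps acid away. The temperature is held at 130 °C so that the product, whose two alkenyl groups are trans-diaxial, should not enter a Cope equilibrium.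

Step 14
Reactants: 23 cyclohexanone
Product: 24 (1S,2R,3R,4R,5R)-5-ethenyl-2-(3-{[(4-methoxyphenyl)methyl]oxy}prop-1-en-2-yl)-5-methyl-4-(prop-1-en-2-yl)-3-[(triethylsilyl)oxy]cyclohexan-1-ol
Conditions: SmI2, THF/MeOH, 0 °C
Reagents that add atoms: none
Why: Single-electron-transfer ketone reduction under thermodynamic control, which should give the equatorial C8 alcohol cis to the C6 silyl ether instead of the axial epimer expected from hydride attack anti to the axial vinyl group.

Step 15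
Reactants: 25 tert-butyl 2-bromopropanoate; 26 diphenyl phosphite
Product: 27 tert-butyl 2-(diphenoxyphosphoryl)propanoate
Conditions: NaH, THF, 0 °C → rt
Reagents that add atoms: none
Why: Michaelis–Becker alkylation of the sodium phosphite with the α-bromo ester.

Step 16
Reactants: 27 diphenyl phosphonate; 28 2-oxoethyl acetate
Product: 29 tert-butyl (2Z)-4-(acetyloxy)-2-methylbut-2-enoate
Conditions: NaH, THF, 0 °C; then 28, −78 → 0 °C
Reagents that add atoms: none
Why: Ando-type Horner–Wadsworth–Emmons olefination, in which the diaryl phosphonate eliminates fast from the kinetically formed adduct and should give the (Z)-trisubstituted enoate.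

Step 17
Reactants: 29 tert-butyl ester
Product: 30 (2Z)-4-(acetyloxy)-2-methylbut-2-enoic acid
Conditions: CF3CO2H, CH2Cl2, 0 °C
Reagents that add atoms: none
Why: Acidolysis of the tert-butyl ester by loss of isobutene, which leaves the primary acetate and the (Z)-alkene untouched.

Step 18
Reactants: 24 cyclohexanol; 30 side-chain acid
Product: 32 (1S,2R,3R,4R,5R)-5-ethenyl-2-(3-{[(4-methoxyphenyl)methyl]oxy}prop-1-en-2-yl)-5-methyl-4-(prop-1-en-2-yl)-3-[(triethylsilyl)oxy]cyclohexyl (2Z)-4-(acetyloxy)-2-methylbut-2-enoate, via trichlorobenzoic mixed anhydride 31 (not isolated)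
Conditions: 2,4,6-trichlorobenzoyl chloride, Et3N, toluene, rt; then 24, 75 °C, no DMAP
Reagents that add atoms: none
Why: Yamaguchi-type esterification run without a nucleophilic catalyst so that the (Z)-enoate is not isomerized by conjugate addition–elimination, the C8 hydroxyl being the only free nucleophile in 24.

Step 19
Reactants: 32 side-chain ester
Product: 33 (1S,2R,3R,4R,5R)-5-ethenyl-2-(3-hydroxyprop-1-en-2-yl)-5-methyl-4-(prop-1-en-2-yl)-3-[(triethylsilyl)oxy]cyclohexyl (2Z)-4-(acetyloxy)-2-methylbut-2-enoate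
Conditions: DDQ, CH2Cl2/pH 7 buffer, 0 °C
Reagents that add atoms: none
Why: Oxidative cleavage of the 4-methoxybenzyl ether by hydride abstraction and hydrolysis, which frees only the C12 allylic alcohol.

Step 20
Reactants: 33 allylic alcohol
Product: 35 2-[(1R,2R,3R,4R,6S)-6-{[(2Z)-4-(acetyloxy)-2-methylbut-2-enoyl]oxy}-4-ethenyl-4-methyl-3-(prop-1-en-2-yl)-2-[(triethylsilyl)oxy]cyclohexyl]prop-2-enoic acid, via enal 34 (not isolated)
Conditions: TEMPO (cat.), PhI(OAc)2, CH2Cl2, rt; then NaClO2, NaH2PO4, 2-methylbut-2-ene, t-BuOH/H2O, 0 °C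
Reagents that add atoms: sodium chlorite [Na+].[O-]Cl=O
Why: Oxoammonium oxidation of the allylic alcohol to the enal followed by Pinnick oxidation, carried out while the C6 hydroxyl is still silylated so that no lactol or lactone can form.

Step 21
Reactants: 35 acrylic acid
Product: 36 2-[(1R,2R,3S,4R,6S)-6-{[(2Z)-4-(acetyloxy)-2-methylbut-2-enoyl]oxy}-4-ethenyl-3-(3-hydroxyprop-1-en-2-yl)-4-methyl-2-[(triethylsilyl)oxy]cyclohexyl]prop-2-enoic acid
Conditions: SeO2 (cat.), t-BuOOH, CH2Cl2, rt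
Reagents that add atoms: selenium dioxide O=[Se]=O; tert-butyl hydroperoxide CC(C)(C)OO
Why: Selenium dioxide allylic oxidation (ene reaction then [2,3]-sigmatropic shift) of the C4 isopropenyl group, the only electron-rich alkene that carries an allylic methyl group, to the primary allylic alcohol.

Step 22
Reactants: 36 silyl ether
Product: 37 2-[(1S,2R,3S,4R,6S)-6-{[(2Z)-4-(acetyloxy)-2-methylbut-2-enoyl]oxy}-4-ethenyl-2-hydroxy-3-(3-hydroxyprop-1-en-2-yl)-4-methylcyclohexyl]prop-2-enoic acid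
Conditions: HF·pyridine, pyridine, THF, 0 °C
Reagents that add atoms: none
Why: Fluoride-mediated cleavage of the triethylsilyl ether under buffered conditions that should neither lactonize the γ-hydroxy acid nor cleave the esters.

**Compound list**

1 | 4-methoxybenzyl alcohol | COc1ccc(CO)cc1 | starting material
2 | 3-chloro-2-(chloromethyl)prop-1-ene | C=C(CCl)CCl | starting material
3 | 1-({[2-(chloromethyl)prop-2-en-1-yl]oxy}methyl)-4-methoxybenzene | COc1ccc(COCC(=C)CCl)cc1 | intermediate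
4 | [2-({[(4-methoxyphenyl)methyl]oxy}methyl)prop-2-en-1-yl]magnesium chloride | COc1ccc(COCC(=C)C[Mg]Cl)cc1 | intermediate
5 | 3-({[(4-methoxyphenyl)methyl]oxy}methyl)but-3-enoic acid | COc1ccc(COCC(=C)CC(=O)O)cc1 | intermediate
6 | (4S)-4-benzyl-1,3-oxazolidin-2-one | O=C1N[C@@H](Cc2ccccc2)CO1 | starting material
7 | 3-({[(4-methoxyphenyl)methyl]oxy}methyl)but-3-enoic 2,2-dimethylpropanoic anhydride | COc1ccc(COCC(=C)CC(=O)OC(=O)C(C)(C)C)cc1 | intermediate
8 | (4S)-4-benzyl-3-[3-({[(4-methoxyphenyl)methyl]oxy}methyl)but-3-enoyl]-1,3-oxazolidin-2-one | COc1ccc(COCC(=C)CC(=O)N2[C@@H](Cc3ccccc3)COC2=O)cc1 | intermediate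
9 | 3-methylbut-2-enal | CC(C)=CC=O | starting material
10 | dibutylboron (Z)-enolate of 8 | CCCCB(CCCC)O/C(=C\C(=C)COCc1ccc(OC)cc1)N1[C@@H](Cc2ccccc2)COC1=O | intermediate
11 | (4S)-4-benzyl-3-[(2S,3R)-3-hydroxy-2-(3-{[(4-methoxyphenyl)methyl]oxy}prop-1-en-2-yl)-5-methylhex-4-enoyl]-1,3-oxazolidin-2-one | O=C(N1[C@@H](Cc2ccccc2)COC1=O)[C@@H](C(=C)COCc1ccc(OC)cc1)[C@H](O)C=C(C)C | intermediate
12 | but-2-ynoic acid | CC#CC(=O)O | starting material
13 | (2Z)-3-iodobut-2-enoic acid | C/C(I)=C/C(=O)O | intermediate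
14 | (4S)-4-benzyl-3-[(2S,3R)-3-{[(2Z)-3-iodobut-2-enoyl]oxy}-2-(3-{[(4-methoxyphenyl)methyl]oxy}prop-1-en-2-yl)-5-methylhex-4-enoyl]-1,3-oxazolidin-2-one | O=C(N1[C@@H](Cc2ccccc2)COC1=O)[C@@H](C(=C)COCc1ccc(OC)cc1)[C@H](OC(=O)/C=C(/C)I)C=C(C)C | intermediate
15 | (4S)-4-benzyl-3-{(2S)-3-({[(4-methoxyphenyl)methyl]oxy}methyl)-2-[(2R,3R)-4-methyl-6-oxo-3-(prop-1-en-2-yl)-3,6-dihydro-2H-pyran-2-yl]but-3-enoyl}-1,3-oxazolidin-2-one | O=C(N1[C@@H](Cc2ccccc2)COC1=O)[C@@H](C(=C)COCc1ccc(OC)cc1)[C@@H]1OC(=O)C=C(C)[C@H]1C(C)=C | intermediate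
16 | (2S)-3-({[(4-methoxyphenyl)methyl]oxy}methyl)-2-[(2R,3R)-4-methyl-6-oxo-3-(prop-1-en-2-yl)-3,6-dihydro-2H-pyran-2-yl]but-3-eneperoxoic acid | OOC(=O)[C@@H](C(=C)COCc1ccc(OC)cc1)[C@@H]1OC(=O)C=C(C)[C@H]1C(C)=C | intermediate
17 | (2S)-3-({[(4-methoxyphenyl)methyl]oxy}methyl)-2-[(2R,3R)-4-methyl-6-oxo-3-(prop-1-en-2-yl)-3,6-dihydro-2H-pyran-2-yl]but-3-enoic acid | OC(=O)[C@@H](C(=C)COCc1ccc(OC)cc1)[C@@H]1OC(=O)C=C(C)[C@H]1C(C)=C | intermediate
18 | (2S,3R,4R,5Z)-3,7-dihydroxy-2-(3-{[(4-methoxyphenyl)methyl]oxy}prop-1-en-2-yl)-5-methyl-4-(prop-1-en-2-yl)hept-5-enoic acid | OC(=O)[C@@H](C(=C)COCc1ccc(OC)cc1)[C@H](O)[C@H](C(C)=C)/C(C)=C\CO | intermediate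
19 | mixed anhydride of 18 (carboxyl group) with 2-methyl-6-nitrobenzoic acid | Cc1cccc([N+](=O)[O-])c1C(=O)OC(=O)[C@@H](C(=C)COCc1ccc(OC)cc1)[C@H](O)[C@H](C(C)=C)/C(C)=C\CO | intermediate
20 | (3S,4R,5R,6Z)-4-hydroxy-3-(3-{[(4-methoxyphenyl)methyl]oxy}prop-1-en-2-yl)-6-methyl-5-(prop-1-en-2-yl)-3,4,5,8-tetrahydro-2H-oxocin-2-one | O=C1OC/C=C(C)\[C@@H](C(C)=C)[C@@H](O)[C@@H]1C(=C)COCc1ccc(OC)cc1 | intermediate
21 | (3S,4R,5R,6Z)-3-(3-{[(4-methoxyphenyl)methyl]oxy}prop-1-en-2-yl)-6-methyl-5-(prop-1-en-2-yl)-4-[(triethylsilyl)oxy]-3,4,5,8-tetrahydro-2H-oxocin-2-one | O=C1OC/C=C(C)\[C@@H](C(C)=C)[C@@H](O[Si](CC)(CC)CC)[C@@H]1C(=C)COCc1ccc(OC)cc1 | intermediate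
22 | (3S,4R,5R,6Z)-3-(3-{[(4-methoxyphenyl)methyl]oxy}prop-1-en-2-yl)-6-methyl-2-methylidene-5-(prop-1-en-2-yl)-4-[(triethylsilyl)oxy]-3,4,5,8-tetrahydro-2H-oxocine | C=C1OC/C=C(C)\[C@@H](C(C)=C)[C@@H](O[Si](CC)(CC)CC)[C@@H]1C(=C)COCc1ccc(OC)cc1 | intermediate
23 | (2S,3R,4R,5R)-5-ethenyl-2-(3-{[(4-methoxyphenyl)methyl]oxy}prop-1-en-2-yl)-5-methyl-4-(prop-1-en-2-yl)-3-[(triethylsilyl)oxy]cyclohexan-1-one | C=C[C@@]1(C)CC(=O)[C@@H](C(=C)COCc2ccc(OC)cc2)[C@H](O[Si](CC)(CC)CC)[C@@H]1C(C)=C | intermediate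
24 | (1S,2R,3R,4R,5R)-5-ethenyl-2-(3-{[(4-methoxyphenyl)methyl]oxy}prop-1-en-2-yl)-5-methyl-4-(prop-1-en-2-yl)-3-[(triethylsilyl)oxy]cyclohexan-1-ol | C=C[C@@]1(C)C[C@H](O)[C@@H](C(=C)COCc2ccc(OC)cc2)[C@H](O[Si](CC)(CC)CC)[C@@H]1C(C)=C | intermediate
25 | tert-butyl 2-bromopropanoate | CC(Br)C(=O)OC(C)(C)C | starting material
26 | diphenyl phosphite | O=[PH](Oc1ccccc1)Oc1ccccc1 | starting material
27 | tert-butyl 2-(diphenoxyphosphoryl)propanoate | CC(C(=O)OC(C)(C)C)P(=O)(Oc1ccccc1)Oc1ccccc1 | intermediate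
28 | 2-oxoethyl acetate | CC(=O)OCC=O | starting material
29 | tert-butyl (2Z)-4-(acetyloxy)-2-methylbut-2-enoate | CC(=O)OC/C=C(/C)C(=O)OC(C)(C)C | intermediate
30 | (2Z)-4-(acetyloxy)-2-methylbut-2-enoic acid | CC(=O)OC/C=C(/C)C(=O)O | intermediate
31 | (2Z)-4-(acetyloxy)-2-methylbut-2-enoic 2,4,6-trichlorobenzoic anhydride | CC(=O)OC/C=C(/C)C(=O)OC(=O)c1c(Cl)cc(Cl)cc1Cl | intermediate
32 | (1S,2R,3R,4R,5R)-5-ethenyl-2-(3-{[(4-methoxyphenyl)methyl]oxy}prop-1-en-2-yl)-5-methyl-4-(prop-1-en-2-yl)-3-[(triethylsilyl)oxy]cyclohexyl (2Z)-4-(acetyloxy)-2-methylbut-2-enoate | C=C[C@@]1(C)C[C@H](OC(=O)/C(C)=C\COC(C)=O)[C@@H](C(=C)COCc2ccc(OC)cc2)[C@H](O[Si](CC)(CC)CC)[C@@H]1C(C)=C | intermediate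
33 | (1S,2R,3R,4R,5R)-5-ethenyl-2-(3-hydroxyprop-1-en-2-yl)-5-methyl-4-(prop-1-en-2-yl)-3-[(triethylsilyl)oxy]cyclohexyl (2Z)-4-(acetyloxy)-2-methylbut-2-enoate | C=C[C@@]1(C)C[C@H](OC(=O)/C(C)=C\COC(C)=O)[C@@H](C(=C)CO)[C@H](O[Si](CC)(CC)CC)[C@@H]1C(C)=C | intermediate
34 | (1S,2R,3R,4R,5R)-5-ethenyl-5-methyl-2-(3-oxoprop-1-en-2-yl)-4-(prop-1-en-2-yl)-3-[(triethylsilyl)oxy]cyclohexyl (2Z)-4-(acetyloxy)-2-methylbut-2-enoate | C=C[C@@]1(C)C[C@H](OC(=O)/C(C)=C\COC(C)=O)[C@@H](C(=C)C=O)[C@H](O[Si](CC)(CC)CC)[C@@H]1C(C)=C | intermediate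
35 | 2-[(1R,2R,3R,4R,6S)-6-{[(2Z)-4-(acetyloxy)-2-methylbut-2-enoyl]oxy}-4-ethenyl-4-methyl-3-(prop-1-en-2-yl)-2-[(triethylsilyl)oxy]cyclohexyl]prop-2-enoic acid | C=C[C@@]1(C)C[C@H](OC(=O)/C(C)=C\COC(C)=O)[C@@H](C(=C)C(=O)O)[C@H](O[Si](CC)(CC)CC)[C@@H]1C(C)=C | intermediate
36 | 2-[(1R,2R,3S,4R,6S)-6-{[(2Z)-4-(acetyloxy)-2-methylbut-2-enoyl]oxy}-4-ethenyl-3-(3-hydroxyprop-1-en-2-yl)-4-methyl-2-[(triethylsilyl)oxy]cyclohexyl]prop-2-enoic acid | C=C[C@@]1(C)C[C@H](OC(=O)/C(C)=C\COC(C)=O)[C@@H](C(=C)C(=O)O)[C@H](O[Si](CC)(CC)CC)[C@@H]1C(=C)CO | intermediate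
37 | 2-[(1S,2R,3S,4R,6S)-6-{[(2Z)-4-(acetyloxy)-2-methylbut-2-enoyl]oxy}-4-ethenyl-2-hydroxy-3-(3-hydroxyprop-1-en-2-yl)-4-methylcyclohexyl]prop-2-enoic acid (CNP0261293.4) | C=C[C@@]1(C)C[C@H](OC(=O)/C(C)=C\COC(C)=O)[C@@H](C(=C)C(=O)O)[C@H](O)[C@@H]1C(=C)CO | target

**Summary**

Total step count: 22. Longest linear sequence: 18 steps (steps 1–4, 6–14, 18–22).

Steps most likely to fail:

Step 13. The enol ether may be lost by hydrolysis or ionization before it rearranges, or the face selectivity at C10 may be poor. The fallback closes the same bond by an ionic route, an intramolecular Tsuji–Trost allylation, setting out from lactone 21 and returning at ketone 23. Lactone 21 is opened with MeNHOMe·HCl and AlMe3 to the hydroxy Weinreb amide F1. MeMgBr converts this into the methyl ketone F2. The allylic alcohol is turned into the methyl carbonate F3 with ClCO2Me and pyridine. Pd(PPh3)4 with pyrrolidine (enamine of the methyl ketone attacking the π-allyl palladium unit) should then close the six-membered ring at C10 to give 23, from which a C10 epimer may have to be separated.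

Step 10. Oligomerization or acylation of the secondary hydroxyl may compete with closure of the eight-membered ring. The fallback closes the ring at the other C–O bond, by carboxylate alkylation instead of acyl activation, setting out from 18 and returning at 20. The primary allylic alcohol of 18 is converted selectively into the allylic chloride F4 by Corey–Kim chlorination (N-chlorosuccinimide, Me2S, CH2Cl2, −20 °C). Cs2CO3 in DMF at high dilution should then displace the chloride with the caesium carboxylate to give 20.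

Step 14. The preference for the equatorial alcohol may be insufficient, the axial epimer arising by delivery of hydrogen anti to the axial vinyl group. The fallback sets out from ketone 23 and returns at ester 32, replacing steps 14 and 18. Ketone 23 is reduced deliberately with LiB(s-Bu)3H (THF, −78 °C) to the axial alcohol F5. This is esterified with acid 30 under Mitsunobu conditions (PPh3, diisopropyl azodicarboxylate, toluene) with inversion at C8 to give 32.

Further compounds
F1 | step 13 | (2S,3R,4R,5Z)-7-hydroxy-N-methoxy-2-(3-{[(4-methoxyphenyl)methyl]oxy}prop-1-en-2-yl)-N,5-dimethyl-4-(prop-1-en-2-yl)-3-[(triethylsilyl)oxy]hept-5-enamide | CON(C)C(=O)[C@@H](C(=C)COCc1ccc(OC)cc1)[C@H](O[Si](CC)(CC)CC)[C@H](C(C)=C)/C(C)=C\CO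
F2 | step 13 | (3S,4R,5R,6Z)-8-hydroxy-3-(3-{[(4-methoxyphenyl)methyl]oxy}prop-1-en-2-yl)-6-methyl-5-(prop-1-en-2-yl)-4-[(triethylsilyl)oxy]oct-6-en-2-one | CC(=O)[C@@H](C(=C)COCc1ccc(OC)cc1)[C@H](O[Si](CC)(CC)CC)[C@H](C(C)=C)/C(C)=C\CO
F3 | step 13 | methyl (2Z,4R,5R,6S)-6-(3-{[(4-methoxyphenyl)methyl]oxy}prop-1-en-2-yl)-3-methyl-7-oxo-4-(prop-1-en-2-yl)-5-[(triethylsilyl)oxy]oct-2-en-1-yl carbonate | CC(=O)[C@@H](C(=C)COCc1ccc(OC)cc1)[C@H](O[Si](CC)(CC)CC)[C@H](C(C)=C)/C(C)=C\COC(=O)OC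
F4 | step 10 | (2S,3R,4R,5Z)-7-chloro-3-hydroxy-2-(3-{[(4-methoxyphenyl)methyl]oxy}prop-1-en-2-yl)-5-methyl-4-(prop-1-en-2-yl)hept-5-enoic acid | OC(=O)[C@@H](C(=C)COCc1ccc(OC)cc1)[C@H](O)[C@H](C(C)=C)/C(C)=C\CCl
F5 | step 14 | (1R,2R,3R,4R,5R)-5-ethenyl-2-(3-{[(4-methoxyphenyl)methyl]oxy}prop-1-en-2-yl)-5-methyl-4-(prop-1-en-2-yl)-3-[(triethylsilyl)oxy]cyclohexan-1-ol | C=C[C@@]1(C)C[C@@H](O)[C@@H](C(=C)COCc2ccc(OC)cc2)[C@H](O[Si](CC)(CC)CC)[C@@H]1C(C)=C
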